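**Retrosynthetic overview**
1. Target 27 comes from pentamer 26 by cleavage of all alkyl ethers; in 26 only the ring C hydroxyl on C3 is free.
2. Feature: ring C carries the ether oxygen to ring B on C1, the ether oxygen to ring D on C4 (para), oxygen on C3 and C5, and hydrogen on C2 and C6. C1–C2 map onto an aryl ethynyl ether and C3–C6 onto a 4-aryloxy-3-ethoxycyclobutenone.
3. Key disconnection: ring C bonds C2–C3 and C1–C6 (C3–C4 is opened and re-closed) lead back to ethynyl ether 9 of the ring A–B phenol and cyclobutenone 21, which carries rings D and E.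
4. 9 comes from ring A–B phenol 5 and trichloroethylene, and 5 from copper-catalysed etherification of 2,4,6-trimethoxyphenol. 21 comes from an aryloxyketene and ethoxyacetylene; the ketene comes from ring D–E phenol 14, made by copper-catalysed etherification and C–H borylation/oxidation.
5. Ring order: rings A, B, D and E are bought as arenes; ring C is the only ring built, last, in step 11.

Key step: step 11

Remark on the chemistry: the hydroxyls of rings A, B, D and E are carried as methyl ethers and the ring C oxygen that stems from ethoxyacetylene as an ethyl ether, since boron tribromide cleaves both kinds in the last step.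
Abbreviations used in names: ArAB = 2,6-dimethoxy-4-(2,4,6-trimethoxyphenoxy)phenyl; ArDE = 3,5-dimethoxy-4-(3,4,5-trimethoxyphenoxy)phenyl.

**Route**

Step 1
Reactants: 1 4-bromo-2,6-dimethoxyphenol
Product: 2 2-(benzyloxy)-5-bromo-1,3-dimethoxybenzene
Conditions: BnBr, K2CO3, DMF, 60 °C
Reagents that add atoms: benzyl bromide, BrCc1ccccc1
Why: Williamson ether synthesis (SN2 of the phenoxide on benzyl bromide) should mask the ring B oxygen that later becomes the ynol ether oxygen.

Step 2
Reactants: 2 2-(benzyloxy)-5-bromo-1,3-dimethoxybenzene; 3 2,4,6-trimethoxyphenol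
Product: 4 2-(benzyloxy)-1,3-dimethoxy-5-(2,4,6-trimethoxyphenoxy)benzene
Conditions: CuI (10 mol%), picolinic acid (20 mol%), K3PO4, DMSO, 100 °C, argon
Reagents that add atoms: none
Why: Ullmann-type copper-catalysed diaryl ether synthesis with picolinic acid as ligand suits a 2,6-disubstituted phenol and an aryl bromide without ortho substituents, and should form the ring A–O–ring B bond.

Step 3
Reactants: 4 2-(benzyloxy)-1,3-dimethoxy-5-(2,4,6-trimethoxyphenoxy)benzene
Product: 5 2,6-dimethoxy-4-(2,4,6-trimethoxyphenoxy)phenol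
Conditions: H2 (1 atm), 10% Pd/C, EtOAc/MeOH, rt
Reagents that add atoms: none
Why: catalytic hydrogenolysis of the benzyl ether should free the ring B phenol while the methyl ethers and the diaryl ether stay intact.

Step 4
Reactants: 5 2,6-dimethoxy-4-(2,4,6-trimethoxyphenoxy)phenol; 6 trichloroethylene
Product: 7 2-[(E)-1,2-dichloroethenyloxy]-1,3-dimethoxy-5-(2,4,6-trimethoxyphenoxy)benzene
Conditions: K2CO3, DMF, 70 °C
Reagents that add atoms: none
Why: carbonate eliminates HCl from trichloroethylene to dichloroacetylene, to which the phenoxide adds in anti fashion (elimination–addition), the standard entry to aryl (E)-1,2-dichlorovinyl ethers.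

Step 5
Reactants: 7 2-[(E)-1,2-dichloroethenyloxy]-1,3-dimethoxy-5-(2,4,6-trimethoxyphenoxy)benzene
Product: 9 2-(ethynyloxy)-1,3-dimethoxy-5-(2,4,6-trimethoxyphenoxy)benzene, via lithium aryloxyacetylide 8 (not isolated)
Conditions: n-BuLi (2.2 equiv), THF, −78 → −40 °C; then H2O, −78 °C; used at once
Reagents that add atoms: none
Why: dehydrochlorination to the chloroalkynyl ether followed by chlorine–lithium exchange (ynol ether synthesis from 1,2-dichlorovinyl ethers) should give acetylide 8, which water protonates at low temperature before ring metalation can compete.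

Step 6
Reactants: 10 2,6-dimethoxyphenol; 11 5-iodo-1,2,3-trimethoxybenzene
Product: 12 5-(2,6-dimethoxyphenoxy)-1,2,3-trimethoxybenzene
Conditions: CuI (10 mol%), picolinic acid (20 mol%), K3PO4, DMSO, 90 °C, argon
Reagents that add atoms: none
Why: the same Ullmann-type etherification, here with an aryl iodide, should form the ring D–O–ring E bond.

Step 7
Reactants: 12 5-(2,6-dimethoxyphenoxy)-1,2,3-trimethoxybenzene
Product: 14 3,5-dimethoxy-4-(3,4,5-trimethoxyphenoxy)phenol, via aryl pinacol boronate 13 (not isolated)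
Conditions: HBpin (1.5 equiv), [Ir(OMe)(cod)]2 (1.5 mol%), 4,4'-di-tert-butyl-2,2'-bipyridine (3 mol%), THF, 80 °C; then KHSO5 (as Oxone), acetone/H2O, rt
Reagents that add atoms: potassium peroxymonosulfate, [K+].[O-]S(=O)(=O)OO
Why: iridium-catalysed C–H borylation is governed by sterics, and of the five aromatic C–H bonds of 12 only the one para to the ether oxygen on the dimethoxyphenoxy ring has no ortho substituent; boronate 13 is then oxidised in the same flask (one-pot borylation/oxidation) to the phenol.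

Step 8
Reactants: 14 3,5-dimethoxy-4-(3,4,5-trimethoxyphenoxy)phenol; 15 ethyl bromoacetate
Product: 17 2-(ArDE-oxy)acetic acid, via ethyl aryloxyacetate 16 (not isolated)
Conditions: K2CO3, MeCN, 60 °C; then aq. NaOH, rt; HCl to pH 2
Reagents that add atoms: sodium hydroxide, [Na+].[OH-]
Why: Williamson alkylation of the unhindered phenoxide followed by saponification in the same flask installs the two carbons that become C4 and C3 of ring C.

Step 9
Reactants: 17 2-(ArDE-oxy)acetic acid
Product: 18 2-(ArDE-oxy)acetyl chloride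
Conditions: (COCl)2 (1.5 equiv), DMF (cat.), CH2Cl2, 0 °C → rt; evaporated and used at once
Reagents that add atoms: oxalyl chloride, O=C(Cl)C(Cl)=O
Why: acid chloride formation through the Vilsmeier-type chloroiminium species runs without a Lewis acid, so the electron-rich rings should not be acylated.

Step 10
Reactants: 18 2-(ArDE-oxy)acetyl chloride; 19 ethoxyacetylene
Product: 21 4-(ArDE-oxy)-3-ethoxycyclobut-2-en-1-one (racemic), via aryloxyketene 20 (not isolated)
Conditions: 18 added over 2 h to 19 (3 equiv) and Et3N (1.5 equiv), Et2O, 0 °C → rt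
Reagents that add atoms: none
Why: triethylamine dehydrochlorinates 18 to aryloxyketene 20, whose carbonyl carbon bonds to the nucleophilic CH terminus of ethoxyacetylene in a ketene–alkyne [2+2] cycloaddition, the established route to 4-substituted 3-ethoxycyclobutenones; the C4 stereocentre forms as a racemate and is erased in step 11.

Step 11
Reactants: 21 4-(ArDE-oxy)-3-ethoxycyclobut-2-en-1-one; 9 2-(ethynyloxy)-1,3-dimethoxy-5-(2,4,6-trimethoxyphenoxy)benzene
Product: 26 5-(ArAB-oxy)-2-(ArDE-oxy)-3-ethoxyphenol, via vinylketene 22 (not isolated), via 4-vinylcyclobutenone 23 (not isolated), via dienylketene 24 (not isolated), via cyclohexadienone 25 (not isolated)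
Conditions: 9 (1.3 equiv), toluene (0.2 M), 80 °C, then 110 °C, sealed tube, argon
Reagents that add atoms: none
Why: Danheiser benzannulation: 21 opens by conrotatory 4π electrocyclic ring opening (the aryloxy group on C4 turning outward) to vinylketene 22, whose ketene C=C adds [2+2] to the alkyne of 9 and so forms ring C bonds C2–C3 and C1–C6 in vinylcyclobutenone 23. A second, reversible 4π opening gives dienylketene 24, and ring C is closed by thermal disrotatory 6π electrocyclisation (bond C3–C4) to cyclohexadienone 25, which tautomerises irreversibly to phenol 26. The closest known reactions are the benzannulations of cyclobutenones with alkoxy- and siloxyacetylenes, of whose ynol ether class an aryl ethynyl ether is a less tested member. No stereocentre is set, since C4 of 21 and the sp3 centres of 23 and 25 all become planar on aromatisation. The step needs one regioselectivity, bonding of the electrophilic ketene carbonyl carbon to the unsubstituted alkyne carbon so that the two aryloxy groups end para on ring C, and the polarisation of the ynol ether (nucleophilic CH terminus, cation stabilised on the oxygen-bearing carbon) secures it. The two ortho methoxy groups of ring B twist the aryl ring away from the ether oxygen lone pair, which then feeds the alkyne, and the aryl group offers no β-hydrogen for retro-ene loss at 110 °C.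

Step 12
Reactants: 26 5-(ArAB-oxy)-2-(ArDE-oxy)-3-ethoxyphenol
Product: 27 5-{2,6-dihydroxy-4-[2,6-dihydroxy-4-[2,6-dihydroxy-4-(2,4,6-trihydroxyphenoxy)phenoxy]phenoxy]phenoxy}benzene-1,2,3-triol (CNP0308003.0)
Conditions: BBr3 (25 equiv), CH2Cl2, −78 °C → rt; then H2O, 0 °C; argon; reverse-phase chromatography
Reagents that add atoms: none
Why: boron tribromide cleaves aryl methyl and aryl ethyl ethers by bromide attack on the O-alkyl carbon of the boron–ether complex and leaves diaryl ether bonds intact, so the ten methyl ethers and the ethyl ether should fall in one operation.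

**Compound list**
1 | 4-bromo-2,6-dimethoxyphenol | COc1cc(Br)cc(OC)c1O | starting material
2 | 2-(benzyloxy)-5-bromo-1,3-dimethoxybenzene | COc1cc(Br)cc(OC)c1OCc1ccccc1 | intermediate
3 | 2,4,6-trimethoxyphenol | COc1cc(OC)c(O)c(OC)c1 | starting material
4 | 2-(benzyloxy)-1,3-dimethoxy-5-(2,4,6-trimethoxyphenoxy)benzene | COc1cc(OC)c(Oc2cc(OC)c(OCc3ccccc3)c(OC)c2)c(OC)c1 | intermediate
5 | 2,6-dimethoxy-4-(2,4,6-trimethoxyphenoxy)phenol (ring A–B phenol) | COc1cc(OC)c(Oc2cc(OC)c(O)c(OC)c2)c(OC)c1 | intermediate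
6 | trichloroethylene | ClC=C(Cl)Cl | starting material
7 | 2-[(E)-1,2-dichloroethenyloxy]-1,3-dimethoxy-5-(2,4,6-trimethoxyphenoxy)benzene | Cl/C=C(/Cl)Oc1c(OC)cc(Oc2c(OC)cc(OC)cc2OC)cc1OC | intermediate
8 | lithium 2-(ArAB-oxy)ethynide (formed in the flask) | [Li]C#COc1c(OC)cc(Oc2c(OC)cc(OC)cc2OC)cc1OC | intermediate
9 | 2-(ethynyloxy)-1,3-dimethoxy-5-(2,4,6-trimethoxyphenoxy)benzene (ethynyl ether of the ring A–B phenol) | C#COc1c(OC)cc(Oc2c(OC)cc(OC)cc2OC)cc1OC | intermediate
10 | 2,6-dimethoxyphenol | COc1cccc(OC)c1O | starting material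
11 | 5-iodo-1,2,3-trimethoxybenzene | COc1cc(I)cc(OC)c1OC | starting material
12 | 5-(2,6-dimethoxyphenoxy)-1,2,3-trimethoxybenzene | COc1cccc(OC)c1Oc1cc(OC)c(OC)c(OC)c1 | intermediate
13 | 2-(ArDE)-4,4,5,5-tetramethyl-1,3,2-dioxaborolane (formed in the flask) | COc1cc(B2OC(C)(C)C(C)(C)O2)cc(OC)c1Oc1cc(OC)c(OC)c(OC)c1 | intermediate
14 | 3,5-dimethoxy-4-(3,4,5-trimethoxyphenoxy)phenol (ring D–E phenol) | COc1cc(O)cc(OC)c1Oc1cc(OC)c(OC)c(OC)c1 | intermediate
15 | ethyl bromoacetate | CCOC(=O)CBr | starting material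
16 | ethyl 2-(ArDE-oxy)acetate (formed in the flask) | CCOC(=O)COc1cc(OC)c(Oc2cc(OC)c(OC)c(OC)c2)c(OC)c1 | intermediate
17 | 2-(ArDE-oxy)acetic acid | OC(=O)COc1cc(OC)c(Oc2cc(OC)c(OC)c(OC)c2)c(OC)c1 | intermediate
18 | 2-(ArDE-oxy)acetyl chloride | O=C(Cl)COc1cc(OC)c(Oc2cc(OC)c(OC)c(OC)c2)c(OC)c1 | intermediate
19 | ethoxyacetylene | C#COCC | starting material
20 | (ArDE-oxy)ketene (formed in the flask) | O=C=COc1cc(OC)c(Oc2cc(OC)c(OC)c(OC)c2)c(OC)c1 | intermediate
21 | 4-(ArDE-oxy)-3-ethoxycyclobut-2-en-1-one (racemic) | CCOC1=CC(=O)C1Oc1cc(OC)c(Oc2cc(OC)c(OC)c(OC)c2)c(OC)c1 | intermediate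
22 | (3Z)-4-(ArDE-oxy)-3-ethoxybuta-1,3-dien-1-one (vinylketene, formed in the flask) | O=C=C/C(OCC)=C/Oc1cc(OC)c(Oc2cc(OC)c(OC)c(OC)c2)c(OC)c1 | intermediate
23 | 3-(ArAB-oxy)-4-[(Z)-2-(ArDE-oxy)-1-ethoxyethenyl]cyclobut-2-en-1-one (racemic, formed in the flask) | O=C1C=C(Oc2c(OC)cc(Oc3c(OC)cc(OC)cc3OC)cc2OC)C1/C(OCC)=C/Oc1cc(OC)c(Oc2cc(OC)c(OC)c(OC)c2)c(OC)c1 | intermediate
24 | (3E,5Z)-3-(ArAB-oxy)-6-(ArDE-oxy)-5-ethoxyhexa-1,3,5-trien-1-one (dienylketene, formed in the flask) | O=C=C/C(Oc1c(OC)cc(Oc2c(OC)cc(OC)cc2OC)cc1OC)=C\C(OCC)=C\Oc1cc(OC)c(Oc2cc(OC)c(OC)c(OC)c2)c(OC)c1 | intermediate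
25 | 3-(ArAB-oxy)-6-(ArDE-oxy)-5-ethoxycyclohexa-2,4-dien-1-one (racemic, formed in the flask) | O=C1C=C(Oc2c(OC)cc(Oc3c(OC)cc(OC)cc3OC)cc2OC)C=C(OCC)C1Oc1cc(OC)c(Oc2cc(OC)c(OC)c(OC)c2)c(OC)c1 | intermediate
26 | 5-(ArAB-oxy)-2-(ArDE-oxy)-3-ethoxyphenol (pentamer, ring C as free phenol) | CCOc1cc(Oc2c(OC)cc(Oc3c(OC)cc(OC)cc3OC)cc2OC)cc(O)c1Oc1cc(OC)c(Oc2cc(OC)c(OC)c(OC)c2)c(OC)c1 | intermediate
27 | 5-{2,6-dihydroxy-4-[2,6-dihydroxy-4-[2,6-dihydroxy-4-(2,4,6-trihydroxyphenoxy)phenoxy]phenoxy]phenoxy}benzene-1,2,3-triol | Oc1cc(O)c(Oc2cc(O)c(Oc3cc(O)c(Oc4cc(O)c(Oc5cc(O)c(O)c(O)c5)c(O)c4)c(O)c3)c(O)c2)c(O)c1 | target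

**Totals**
Total step count: 12.
Longest linear sequence: 7 steps (steps 6, 7, 8, 9, 10, 11, 12; the branch through steps 1 to 5 is equally long).

**Steps most likely to fail**

Step 11. The terminal aryl ethynyl ether may oligomerise or add the product phenol faster than it intercepts the vinylketene, and the vinylketene may then be lost to dimerisation or to acylation of 26. The fallback sets out from 5 and comes back at 27; it builds ring C and ring D as arenes by repeating the chemistry of steps 2 and 3. Phenol 5 and bromide 2 under CuI, picolinic acid and K3PO4 in DMSO should give the benzyl-protected trimer F1, and hydrogenolysis over Pd/C the trimer phenol F2. A second coupling with 2 should give the benzyl-protected tetramer F3, and hydrogenolysis the tetramer phenol F4. Coupling of F4 with iodide 11 should give the permethylated pentamer F5, which BBr3 under the conditions of step 12 should convert into 27.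

Step 5. The terminal aryl ethynyl ether may oligomerise or hydrate during work-up and concentration, and n-butyllithium may metalate ring A between its methoxy groups if the exchange is slow. The fallback sets out from 8 and comes back at 26. Acetylide 8 is quenched with Me3SiCl instead of water to give the storable C-silyl ynol ether F6. F6 is heated with 21 as in step 11; the silicon-bearing carbon is the nucleophilic alkyne terminus, so the regiochemistry is unchanged and the C2-silylated pentamer phenol F7 should result. CF3CO2H in CH2Cl2 should then remove the aryl silane by ipso-protodesilylation to give 26.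

Step 12. Some of the eleven ethers may survive, giving partly alkylated polyphenols that do not separate from the very polar product, and the pyrogallol-type ring E may oxidise in air during isolation. The fallback sets out from 26 and comes back at 27. The crude product of the BBr3 reaction is not isolated as the free polyphenol but acetylated at once (Ac2O, pyridine, DMAP) to the dodecaacetate F8, which can be purified on silica and separated from partly alkylated material. Acid-catalysed methanolysis (HCl from AcCl in MeOH, rt, argon) should then release 27 under non-oxidising conditions.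

**Further compounds**
F1 | step 11 | benzyl-protected trimer, 2-(benzyloxy)-1,3-dimethoxy-5-(ArAB-oxy)benzene | COc1cc(OC)c(Oc2cc(OC)c(Oc3cc(OC)c(OCc4ccccc4)c(OC)c3)c(OC)c2)c(OC)c1
F2 | step 11 | trimer phenol, 2,6-dimethoxy-4-(ArAB-oxy)phenol | COc1cc(OC)c(Oc2cc(OC)c(Oc3cc(OC)c(O)c(OC)c3)c(OC)c2)c(OC)c1
F3 | step 11 | benzyl-protected tetramer | COc1cc(OC)c(Oc2cc(OC)c(Oc3cc(OC)c(Oc4cc(OC)c(OCc5ccccc5)c(OC)c4)c(OC)c3)c(OC)c2)c(OC)c1
F4 | step 11 | tetramer phenol | COc1cc(OC)c(Oc2cc(OC)c(Oc3cc(OC)c(Oc4cc(OC)c(O)c(OC)c4)c(OC)c3)c(OC)c2)c(OC)c1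
F5 | step 11 | permethylated pentamer | COc1cc(OC)c(Oc2cc(OC)c(Oc3cc(OC)c(Oc4cc(OC)c(Oc5cc(OC)c(OC)c(OC)c5)c(OC)c4)c(OC)c3)c(OC)c2)c(OC)c1
F6 | step 5 | trimethyl[(ArAB-oxy)ethynyl]silane | C[Si](C)(C)C#COc1c(OC)cc(Oc2c(OC)cc(OC)cc2OC)cc1OC
F7 | step 5 | 3-(ArAB-oxy)-6-(ArDE-oxy)-5-ethoxy-2-(trimethylsilyl)phenol | CCOc1cc(Oc2c(OC)cc(Oc3c(OC)cc(OC)cc3OC)cc2OC)c([Si](C)(C)C)c(O)c1Oc1cc(OC)c(Oc2cc(OC)c(OC)c(OC)c2)c(OC)c1
F8 | step 12 | dodecaacetate of 27 | CC(=O)Oc1cc(OC(C)=O)c(Oc2cc(OC(C)=O)c(Oc3cc(OC(C)=O)c(Oc4cc(OC(C)=O)c(Oc5cc(OC(C)=O)c(OC(C)=O)c(OC(C)=O)c5)c(OC(C)=O)c4)c(OC(C)=O)c3)c(OC(C)=O)c2)c(OC(C)=O)c1
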